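**Retrosynthetic overview**

- The strategy rests on ring A, the 2-ethyl-4,6-dihydroxyphenyl ring. Its C1 carries the ketone, C2 the ethyl group, and C4 and C6 the hydroxyls, so the two oxygens are meta to each other and one is ortho to the acyl carbon. This is the pattern an alkynyl ketone and a 1,3-dioxygenated diene give.
- Last ring: the 4-hydroxy-2-pyranone comes from an arylacetic acid and 2,2,6-trimethyl-1,3-dioxin-4-one by C-acylation and acylketene cyclisation. The acid comes from an allyl group on ring B by oxidative cleavage.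
- Key disconnection: ring A bonds C1–C6 and C2–C3, made by [4+2] benzannulation of an aryl ynone with 1-methoxy-1,3-bis(trimethylsilyloxy)buta-1,3-diene and aromatisation by loss of methanol.
- The ynone comes from 2-methoxy-6-(prop-2-enyl)benzaldehyde (aryl triflate, Stille allylation) and but-1-yne. The diene comes from methyl acetoacetate.
- Ring order: ring B is bought, ring A is closed in step 7, the pyranone ring in step 12. Phenols travel as methyl ethers and are freed in the last step.

Key step: step 7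

Assumption: the double-bond geometry of the silyl enol ether and of the silyloxydiene has no bearing on the benzannulation, so one isomer of each is drawn. The target has no stereocentre.

**Route**

Step 1
Reactants: 1 2-hydroxy-6-methoxybenzaldehyde
Product: 2 2-formyl-3-methoxyphenyl trifluoromethanesulfonate
Conditions: Tf2O, pyridine, CH2Cl2, 0 °C
Reagents that add atoms: trifluoromethanesulfonic anhydride, O=S(=O)(OS(=O)(=O)C(F)(F)F)C(F)(F)F
Why: Triflation of a phenol with Tf2O and pyridine is routine, and the aldehyde is inert to these conditions.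

Step 2
Reactants: 2 2-formyl-3-methoxyphenyl trifluoromethanesulfonate; 3 tributyl(prop-2-enyl)stannane
Product: 4 2-methoxy-6-(prop-2-enyl)benzaldehyde
Conditions: Pd(PPh3)4 (5 mol %), LiCl (3 equiv), DMF, 90 °C
Reagents that add atoms: none
Why: Stille coupling of an aryl triflate activated by the ortho formyl group (oxidative addition to zerovalent palladium, chloride-assisted transmetalation) should install the allyl group; an allylstannane is used because, unlike an allylboronate, it does not add to a free aldehyde without a Lewis acid.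

Step 3
Reactants: 4 2-methoxy-6-(prop-2-enyl)benzaldehyde; 5 but-1-yne
Product: 7 racemic 1-[2-methoxy-6-(prop-2-enyl)phenyl]pent-2-yn-1-ol, via but-1-ynyllithium 6 (not isolated)
Conditions: n-BuLi, THF, −78 °C; then 4, −78 to 0 °C; then H2O
Reagents that add atoms: none
Why: 1,2-Addition of a lithium acetylide to an aldehyde; the slim sp nucleophile should reach the flanked formyl group, and the carbinol stereocentre forms racemic and is erased in step 4.

Step 4
Reactants: 7 racemic 1-[2-methoxy-6-(prop-2-enyl)phenyl]pent-2-yn-1-ol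
Product: 8 1-[2-methoxy-6-(prop-2-enyl)phenyl]pent-2-yn-1-one
Conditions: MnO2 (excess), CH2Cl2, rt
Reagents that add atoms: none
Why: MnO2 oxidation is selective for benzylic and propargylic alcohols and should leave the allyl group and the alkyne untouched.

Step 5
Reactants: 9 methyl acetoacetate
Product: 10 methyl 3-(trimethylsilyloxy)but-2-enoate
Conditions: TMSCl, Et3N, hexane, rt
Reagents that add atoms: chlorotrimethylsilane, C[Si](C)(C)Cl
Why: O-Silylation of the enol of a β-keto ester with TMSCl and Et3N (silyl enol ether formation).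

Step 6
Reactants: 10 methyl 3-(trimethylsilyloxy)but-2-enoate
Product: 12 1-methoxy-1,3-bis(trimethylsilyloxy)buta-1,3-diene, via lithium dienolate 11 (not isolated)
Conditions: LiN(i-Pr)2 (LDA), THF, −78 °C; then TMSCl, −78 to 0 °C
Reagents that add atoms: chlorotrimethylsilane, C[Si](C)(C)Cl
Why: γ-Deprotonation of the vinylogous ester gives the extended dienolate, which is O-silylated to the ketene silyl acetal diene.

Step 7
Reactants: 8 1-[2-methoxy-6-(prop-2-enyl)phenyl]pent-2-yn-1-one; 12 1-methoxy-1,3-bis(trimethylsilyloxy)buta-1,3-diene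
Product: 15 (2-ethyl-4,6-dihydroxyphenyl)[2-methoxy-6-(prop-2-enyl)phenyl]methanone, via cyclohexadiene cycloadduct 13 (not isolated), via bis(trimethylsilyl) ether 14 (not isolated)
Conditions: 12 (3 equiv), toluene, 110 °C, sealed tube; then 1 M HCl, THF, rt
Reagents that add atoms: none
Why: The electron-rich diene 12 (largest HOMO coefficient at its terminal CH2) and the ynone 8 (largest LUMO coefficient at the ethyl-bearing β-carbon) should combine on heating in a [4+2] cycloaddition, either concerted but asynchronous or as a Mukaiyama–Michael addition followed by 6-exo-trig Claisen-type closure of the α-carbon onto the ester-level carbon, both paths closing the same six-membered ring A by intermolecular annulation. The closest known reaction type is the Diels–Alder benzannulation of 1-alkoxy-1,3-bis(silyloxy)butadienes with acetylenic ketones and esters, which gives resorcinols. Cycloadduct 13 should aromatise by 1,4-elimination of methanol to 14, and dilute acid hydrolyses the two aryl silyl ethers; the ketal stereocentre of 13 is lost on aromatisation, so no stereocontrol is needed. Regioselectivity (hydroxyl ortho to the ketone, ethyl on the other ortho carbon) is secured by the polarity match of the diene terminus with the ynone β-carbon. Chemoselectivity for conjugate attack over 1,2-addition is secured by the absence of a Lewis acid and by the 2,6-disubstituted aryl group that shields the carbonyl, and the unactivated allyl group is no dienophile. The crowded diaryl ketone thus arises without attack of any nucleophile on a hindered aryl carbonyl.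

Step 8
Reactants: 15 (2-ethyl-4,6-dihydroxyphenyl)[2-methoxy-6-(prop-2-enyl)phenyl]methanone
Product: 16 (2-ethyl-4,6-dimethoxyphenyl)[2-methoxy-6-(prop-2-enyl)phenyl]methanone
Conditions: MeI, K2CO3, DMF, 50 °C
Reagents that add atoms: iodomethane, CI
Why: Williamson O-methylation of both phenols, with mild heating for the hydrogen-bonded ortho hydroxyl; methyl ethers are chosen because their final cleavage releases only bromomethane, whereas acetal groups would release formaldehyde, which condenses with 4-hydroxypyranones.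

Step 9
Reactants: 16 (2-ethyl-4,6-dimethoxyphenyl)[2-methoxy-6-(prop-2-enyl)phenyl]methanone
Product: 18 2-[2-(2-ethyl-4,6-dimethoxybenzoyl)-3-methoxyphenyl]acetaldehyde, via vicinal diol 17 (not isolated)
Conditions: OsO4 (2 mol %), NaIO4 (4 equiv), 2,6-lutidine, dioxane–H2O (3:1), rt
Reagents that add atoms: osmium tetroxide, O=[Os](=O)(=O)=O (catalytic oxygen carrier); sodium periodate, [Na+].[O-]I(=O)(=O)=O (terminal oxidant)
Why: Lemieux–Johnson cleavage (catalytic dihydroxylation, then periodate glycol cleavage) acts only on the terminal alkene and spares the electron-rich arenes that ozone or RuO4 could attack.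

Step 10
Reactants: 18 2-[2-(2-ethyl-4,6-dimethoxybenzoyl)-3-methoxyphenyl]acetaldehyde
Product: 19 2-[2-(2-ethyl-4,6-dimethoxybenzoyl)-3-methoxyphenyl]acetic acid
Conditions: NaClO2, NaH2PO4, 2-methyl-2-butene (excess), t-BuOH–H2O, rt
Reagents that add atoms: sodium chlorite, [Na+].[O-]Cl=O
Why: Pinnick oxidation converts the aldehyde to the acid without touching the ketone or the ethers, the alkene scavenger removing the HOCl that could chlorinate the dimethoxyarene.

Step 11
Reactants: 19 2-[2-(2-ethyl-4,6-dimethoxybenzoyl)-3-methoxyphenyl]acetic acid; 20 2,2,6-trimethyl-4H-1,3-dioxin-4-one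
Product: 23 6-{3-[2-(2-ethyl-4,6-dimethoxybenzoyl)-3-methoxyphenyl]-2-oxopropyl}-2,2-dimethyl-4H-1,3-dioxin-4-one, via acyl imidazole 21 (not isolated), via lithium dienolate 22 (not isolated)
Conditions: 19, 1,1'-carbonyldiimidazole (CDI), THF, rt; separately 20, LiN(SiMe3)2, THF, −78 °C; add 21 to 22 (3.5 equiv), −78 °C; then 1 M HCl
Reagents that add atoms: none
Why: Claisen-type C-acylation of the dioxinone lithium dienolate at its γ-carbon by an N-acylimidazole; the tetra-ortho-substituted diaryl ketone is too hindered to compete, and the excess dienolate covers the imidazole set free on activation and the acidic product.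

Step 12
Reactants: 23 6-{3-[2-(2-ethyl-4,6-dimethoxybenzoyl)-3-methoxyphenyl]-2-oxopropyl}-2,2-dimethyl-4H-1,3-dioxin-4-one
Product: 25 6-{[2-(2-ethyl-4,6-dimethoxybenzoyl)-3-methoxyphenyl]methyl}-4-hydroxy-2H-pyran-2-one, via acylketene 24 (not isolated)
Conditions: toluene, 110 °C
Reagents that add atoms: none
Why: Thermal retro-[4+2] loss of acetone from the dioxinone gives an acylketene, which the enol oxygen of the δ-ketone should trap intramolecularly to close the 4-hydroxy-2-pyranone.

Step 13
Reactants: 25 6-{[2-(2-ethyl-4,6-dimethoxybenzoyl)-3-methoxyphenyl]methyl}-4-hydroxy-2H-pyran-2-one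
Product: 26 6-{[2-(2-ethyl-4,6-dihydroxybenzoyl)-3-hydroxyphenyl]methyl}-4-hydroxy-2H-pyran-2-one
Conditions: BBr3 (8 equiv), CH2Cl2, −78 °C to rt; then H2O
Reagents that add atoms: none
Why: BBr3 cleavage of aryl methyl ethers; the two ethers ortho to the ketone should cleave with chelation assistance and the para ether at room temperature, while the pyranone is held as its boron enolate and returned on hydrolysis.

**Compound list**

1 | 2-hydroxy-6-methoxybenzaldehyde | COc1cccc(O)c1C=O | starting material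
2 | 2-formyl-3-methoxyphenyl trifluoromethanesulfonate | COc1cccc(OS(=O)(=O)C(F)(F)F)c1C=O | intermediate
3 | tributyl(prop-2-enyl)stannane | C=CC[Sn](CCCC)(CCCC)CCCC | starting material
4 | 2-methoxy-6-(prop-2-enyl)benzaldehyde | COc1cccc(CC=C)c1C=O | intermediate
5 | but-1-yne | CCC#C | starting material
6 | but-1-ynyllithium | CCC#C[Li] | intermediate (not isolated)
7 | 1-[2-methoxy-6-(prop-2-enyl)phenyl]pent-2-yn-1-ol, racemic | CCC#CC(O)c1c(OC)cccc1CC=C | intermediate
8 | 1-[2-methoxy-6-(prop-2-enyl)phenyl]pent-2-yn-1-one | CCC#CC(=O)c1c(OC)cccc1CC=C | intermediate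
9 | methyl acetoacetate | COC(=O)CC(C)=O | starting material
10 | methyl 3-(trimethylsilyloxy)but-2-enoate (E isomer drawn) | C/C(O[Si](C)(C)C)=C\C(=O)OC | intermediate
11 | lithium dienolate of 10, lithium 1-methoxy-3-(trimethylsilyloxy)buta-1,3-dien-1-olate | C=C(O[Si](C)(C)C)C=C(OC)O[Li] | intermediate (not isolated)
12 | 1-methoxy-1,3-bis(trimethylsilyloxy)buta-1,3-diene (Z isomer drawn) | CO/C(O[Si](C)(C)C)=C/C(=C)O[Si](C)(C)C | intermediate
13 | [2-ethyl-6-methoxy-4,6-bis(trimethylsilyloxy)cyclohexa-1,4-dien-1-yl][2-methoxy-6-(prop-2-enyl)phenyl]methanone, racemic | CCC1=C(C(=O)c2c(OC)cccc2CC=C)C(OC)(O[Si](C)(C)C)C=C(O[Si](C)(C)C)C1 | intermediate (not isolated)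
14 | [2-ethyl-4,6-bis(trimethylsilyloxy)phenyl][2-methoxy-6-(prop-2-enyl)phenyl]methanone | CCc1cc(O[Si](C)(C)C)cc(O[Si](C)(C)C)c1C(=O)c1c(OC)cccc1CC=C | intermediate (not isolated)
15 | (2-ethyl-4,6-dihydroxyphenyl)[2-methoxy-6-(prop-2-enyl)phenyl]methanone | CCc1cc(O)cc(O)c1C(=O)c1c(OC)cccc1CC=C | intermediate
16 | (2-ethyl-4,6-dimethoxyphenyl)[2-methoxy-6-(prop-2-enyl)phenyl]methanone | CCc1cc(OC)cc(OC)c1C(=O)c1c(OC)cccc1CC=C | intermediate
17 | (2-ethyl-4,6-dimethoxyphenyl)[2-(2,3-dihydroxypropyl)-6-methoxyphenyl]methanone, racemic | CCc1cc(OC)cc(OC)c1C(=O)c1c(OC)cccc1CC(O)CO | intermediate (not isolated)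
18 | 2-[2-(2-ethyl-4,6-dimethoxybenzoyl)-3-methoxyphenyl]acetaldehyde | CCc1cc(OC)cc(OC)c1C(=O)c1c(OC)cccc1CC=O | intermediate
19 | 2-[2-(2-ethyl-4,6-dimethoxybenzoyl)-3-methoxyphenyl]acetic acid | CCc1cc(OC)cc(OC)c1C(=O)c1c(OC)cccc1CC(=O)O | intermediate
20 | 2,2,6-trimethyl-4H-1,3-dioxin-4-one | CC1=CC(=O)OC(C)(C)O1 | starting material
21 | 2-[2-(2-ethyl-4,6-dimethoxybenzoyl)-3-methoxyphenyl]-1-(imidazol-1-yl)ethanone | CCc1cc(OC)cc(OC)c1C(=O)c1c(OC)cccc1CC(=O)n1ccnc1 | intermediate (not isolated)
22 | lithium 2,2-dimethyl-6-methylidene-6H-1,3-dioxin-4-olate | C=C1C=C(O[Li])OC(C)(C)O1 | intermediate (not isolated)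
23 | 6-{3-[2-(2-ethyl-4,6-dimethoxybenzoyl)-3-methoxyphenyl]-2-oxopropyl}-2,2-dimethyl-4H-1,3-dioxin-4-one | CCc1cc(OC)cc(OC)c1C(=O)c1c(OC)cccc1CC(=O)CC1=CC(=O)OC(C)(C)O1 | intermediate
24 | 6-[2-(2-ethyl-4,6-dimethoxybenzoyl)-3-methoxyphenyl]-3,5-dioxohex-1-en-1-one (acylketene) | CCc1cc(OC)cc(OC)c1C(=O)c1c(OC)cccc1CC(=O)CC(=O)C=C=O | intermediate (not isolated)
25 | 6-{[2-(2-ethyl-4,6-dimethoxybenzoyl)-3-methoxyphenyl]methyl}-4-hydroxy-2H-pyran-2-one | CCc1cc(OC)cc(OC)c1C(=O)c1c(OC)cccc1Cc1cc(O)cc(=O)o1 | intermediate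
26 | 6-{[2-(2-ethyl-4,6-dihydroxybenzoyl)-3-hydroxyphenyl]methyl}-4-hydroxy-2H-pyran-2-one | CCc1cc(O)cc(O)c1C(=O)c1c(O)cccc1Cc1cc(O)cc(=O)o1 | target

**Step count**

Total: 13 steps. Longest linear sequence: 11 steps (steps 1–4 and 7–13); steps 5–6 make the diene.

**Steps most likely to fail**

Step 7. The cycloaddition at the β-ethyl-substituted alkyne may be slow enough that thermal silyl migration and decomposition of the diene win. Aromatisation may also go partly by loss of silanol instead of methanol, which would leave a methyl ether at C6; step 8 would still converge on 16. The fallback sets out from aldehyde 4 and comes back at 16, building the diaryl ketone by aryl-metal addition. Commercial 1-ethyl-3,5-dimethoxybenzene would be brominated with N-bromosuccinimide in MeCN at 0 °C, ortho to the ethyl group and para to a methoxy group, to give 2-bromo-1-ethyl-3,5-dimethoxybenzene F1. Bromine–lithium exchange (n-BuLi, THF, −78 °C) would give (2-ethyl-4,6-dimethoxyphenyl)lithium F2. This would add to 4 to give racemic (2-ethyl-4,6-dimethoxyphenyl)[2-methoxy-6-(prop-2-enyl)phenyl]methanol F3. Oxidation of F3 with Dess–Martin periodinane in CH2Cl2 would give 16.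

Step 11. Proton transfer from the acidic benzylic CH2 of the acyl imidazole to the dienolate (ketene formation, self-condensation) may outrun C-acylation. The fallback sets out from aldehyde 18 and comes back at 23, replacing acylation by aldol addition and oxidation. Dioxinone 20 would be converted (LDA, then TMSCl, THF, −78 °C) into its silyl dienol ether, 2,2-dimethyl-4-methylidene-6-(trimethylsilyloxy)-4H-1,3-dioxine F4. A vinylogous Mukaiyama aldol addition of F4 to 18 (BF3·OEt2, CH2Cl2, −78 °C) would give racemic 6-{3-[2-(2-ethyl-4,6-dimethoxybenzoyl)-3-methoxyphenyl]-2-hydroxypropyl}-2,2-dimethyl-4H-1,3-dioxin-4-one F5. Dess–Martin oxidation of F5 would give 23.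

Step 13. Cleavage of the para ether may stay incomplete, or long exposure to BBr3 may drive acid-promoted condensation of the pyranone with the activated ketone. The fallback sets out from 15 and comes back at the target 26, using benzyl ethers that are removed by neutral hydrogenolysis.
- BCl3 (CH2Cl2, −78 to 0 °C) would cleave the chelated ring B methyl ether of 15 to give (2-ethyl-4,6-dihydroxyphenyl)[2-hydroxy-6-(prop-2-enyl)phenyl]methanone F6.
- BnBr, K2CO3, DMF would give [2-ethyl-4,6-bis(benzyloxy)phenyl][2-benzyloxy-6-(prop-2-enyl)phenyl]methanone F7.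
- The conditions of step 9 would give, through racemic [2-ethyl-4,6-bis(benzyloxy)phenyl][2-benzyloxy-6-(2,3-dihydroxypropyl)phenyl]methanone F8, the aldehyde 2-{3-benzyloxy-2-[2-ethyl-4,6-bis(benzyloxy)benzoyl]phenyl}acetaldehyde F9.
- The conditions of step 10 would give 2-{3-benzyloxy-2-[2-ethyl-4,6-bis(benzyloxy)benzoyl]phenyl}acetic acid F10.
- The conditions of step 11 would give, through 2-{3-benzyloxy-2-[2-ethyl-4,6-bis(benzyloxy)benzoyl]phenyl}-1-(imidazol-1-yl)ethanone F11 and dienolate 22, the keto-dioxinone 6-(3-{3-benzyloxy-2-[2-ethyl-4,6-bis(benzyloxy)benzoyl]phenyl}-2-oxopropyl)-2,2-dimethyl-4H-1,3-dioxin-4-one F12.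
- Heating in toluene at 110 °C would give, through the acylketene 6-{3-benzyloxy-2-[2-ethyl-4,6-bis(benzyloxy)benzoyl]phenyl}-3,5-dioxohex-1-en-1-one F13, the pyranone 6-({3-benzyloxy-2-[2-ethyl-4,6-bis(benzyloxy)benzoyl]phenyl}methyl)-4-hydroxy-2H-pyran-2-one F14.
- Hydrogenolysis of F14 (H2, 10% Pd/C, EtOAc, rt) would give 26.

**Further compounds**

F1 | step 7 | 2-bromo-1-ethyl-3,5-dimethoxybenzene | CCc1cc(OC)cc(OC)c1Br
F2 | step 7 | (2-ethyl-4,6-dimethoxyphenyl)lithium | CCc1cc(OC)cc(OC)c1[Li]
F3 | step 7 | (2-ethyl-4,6-dimethoxyphenyl)[2-methoxy-6-(prop-2-enyl)phenyl]methanol, racemic | CCc1cc(OC)cc(OC)c1C(O)c1c(OC)cccc1CC=C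
F4 | step 11 | 2,2-dimethyl-4-methylidene-6-(trimethylsilyloxy)-4H-1,3-dioxine | C=C1C=C(O[Si](C)(C)C)OC(C)(C)O1
F5 | step 11 | 6-{3-[2-(2-ethyl-4,6-dimethoxybenzoyl)-3-methoxyphenyl]-2-hydroxypropyl}-2,2-dimethyl-4H-1,3-dioxin-4-one, racemic | CCc1cc(OC)cc(OC)c1C(=O)c1c(OC)cccc1CC(O)CC1=CC(=O)OC(C)(C)O1
F6 | step 13 | (2-ethyl-4,6-dihydroxyphenyl)[2-hydroxy-6-(prop-2-enyl)phenyl]methanone | CCc1cc(O)cc(O)c1C(=O)c1c(O)cccc1CC=C
F7 | step 13 | [2-ethyl-4,6-bis(benzyloxy)phenyl][2-benzyloxy-6-(prop-2-enyl)phenyl]methanone | CCc1cc(OCc2ccccc2)cc(OCc2ccccc2)c1C(=O)c1c(OCc2ccccc2)cccc1CC=C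
F8 | step 13 | [2-ethyl-4,6-bis(benzyloxy)phenyl][2-benzyloxy-6-(2,3-dihydroxypropyl)phenyl]methanone, racemic | CCc1cc(OCc2ccccc2)cc(OCc2ccccc2)c1C(=O)c1c(OCc2ccccc2)cccc1CC(O)CO
F9 | step 13 | 2-{3-benzyloxy-2-[2-ethyl-4,6-bis(benzyloxy)benzoyl]phenyl}acetaldehyde | CCc1cc(OCc2ccccc2)cc(OCc2ccccc2)c1C(=O)c1c(OCc2ccccc2)cccc1CC=O
F10 | step 13 | 2-{3-benzyloxy-2-[2-ethyl-4,6-bis(benzyloxy)benzoyl]phenyl}acetic acid | CCc1cc(OCc2ccccc2)cc(OCc2ccccc2)c1C(=O)c1c(OCc2ccccc2)cccc1CC(=O)O
F11 | step 13 | 2-{3-benzyloxy-2-[2-ethyl-4,6-bis(benzyloxy)benzoyl]phenyl}-1-(imidazol-1-yl)ethanone | CCc1cc(OCc2ccccc2)cc(OCc2ccccc2)c1C(=O)c1c(OCc2ccccc2)cccc1CC(=O)n1ccnc1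
F12 | step 13 | 6-(3-{3-benzyloxy-2-[2-ethyl-4,6-bis(benzyloxy)benzoyl]phenyl}-2-oxopropyl)-2,2-dimethyl-4H-1,3-dioxin-4-one | CCc1cc(OCc2ccccc2)cc(OCc2ccccc2)c1C(=O)c1c(OCc2ccccc2)cccc1CC(=O)CC1=CC(=O)OC(C)(C)O1
F13 | step 13 | 6-{3-benzyloxy-2-[2-ethyl-4,6-bis(benzyloxy)benzoyl]phenyl}-3,5-dioxohex-1-en-1-one | CCc1cc(OCc2ccccc2)cc(OCc2ccccc2)c1C(=O)c1c(OCc2ccccc2)cccc1CC(=O)CC(=O)C=C=O
F14 | step 13 | 6-({3-benzyloxy-2-[2-ethyl-4,6-bis(benzyloxy)benzoyl]phenyl}methyl)-4-hydroxy-2H-pyran-2-one | CCc1cc(OCc2ccccc2)cc(OCc2ccccc2)c1C(=O)c1c(OCc2ccccc2)cccc1Cc1cc(O)cc(=O)o1
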